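Noon operator to you, who take over this flask.

- noon: Z 0.50 mM; the very flask that is asked about, followed so far
- flask: Z 0.50 mM; time 6.0 min

noon run (percent of the Z charged)

| time / s | J / % | Z / % |
|---|---|---|
| 10.0 | 26.0 | 45.5 |
| 15.0 | 43.6 | 21.0 |
| 25.0 | 67.5 | 0 |
| 40.0 | 70.6 | 0 |
| 60.0 | 69.1 | 0 |
| 120 | 63.6 | 0 |

(readings scatter by 0.5 percentage points)

- Z is a solid; its amount is given per volume of the solution
- at the start none of Z is in solution

1. time up to 6.0 min at which J stands highest
2. the amount of J, in percent of the Z charged, at that time

1. Now: Z reads 0% from 25.0 s on, and [J] is falling, 69.1% at 60.0 s and 63.6% at 120 s.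
2. Replace that stretch by its mean: divide the fall per minute by the square of the geometric mean [J], as fractions of the charge. That gives 0.125 min⁻¹: the drain constant, the rise of 1/[J] per minute, an apparent second-order rate constant. Second order is my trial, since two readings cannot show the order.
3. Run back to 40.0 s, this line gives 71.2%, above the reading by 0.55 percentage points, against a scatter of 0.5 points. So I put the top of this flask just before 40.0 s, near 71.2%.
4. Don't wait: run forward, the line gives 48.2% at 6.0 min, less than the reading at 40.0 s.

The forecast says 0.7 min and 70.8%: “The peak comes when feed equals loss”. My top stands earlier than its time.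

    J → Q (k = 1.02 × 10⁻⁴ s⁻¹)
    X ⇌ J (K = 9.00, k = 0.170 s⁻¹)
    2 X → D (k = 181 M⁻¹ s⁻¹)
    Z ⇌ X, rate k4*(cs4 - [X]) while solid is left; crystals form when [X] > cs4 (solubility = 0.380 mM, k = 0.0936 s⁻¹)

This flask tops at 0.589 min with 70.8%, earlier than the forecast's time. From that top the drain constant gives 47.9% at 6.0 min, and the flask holds 48.9%. The neighbour flask is charged with 0.20 mM of Z, with the time and all else held. A second-order drain on fractions scales with the charge, so its constant is 0.0501 min⁻¹. Starting from its best of 76.8% and counting the whole 6.0 min, this gives 62.4%. The neighbour flask holds 62.8% of J at 6.00 min.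

The runs were generated by integration from invented constants; scatter was added.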